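The retrosynthesis traces C4'-H of ring B back to a C4' allyl ester, which is lost at the end as CO2. Ring B is then cut at C1'-C6' and C4'-C5' into a 2-pyrone and a silyl ynol ether.
Enabling feature: ring B is bound through C1' to benzofuran C2, carries oxygen at C3' and C5' on either side of C4'-H, and has prenyl at C2' and C6'. C1' to C4' therefore map onto C6 to C3 of a 4-oxy-5-prenyl-2-pyrone, C5'/C6' map onto an O-substituted prenylalkyne, and C4' can hold the ester that activates the diene.
The pyrone is cut at C5-C6 (dianion acylation), O1-C2 (lactonisation) and C3-CO2 (lithiation). This gives a benzofuran-2-carboxylate, γ-prenylated methyl acetoacetate and allyl chloroformate.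
Forward order: the furan ring is built onto ring A (step 3), the 2-pyrone ring is closed (step 5), and the pyrone is turned into ring B (step 10). Desilylation, MOM removal and deallylation-decarboxylation follow.
Stereochemistry: the target has no stereocentre and no E/Z alkene. The centres that appear in two transient intermediates are erased in the same flask.

Key step: step 10

Assumption: prenyl means 3-methylbut-2-en-1-yl and MOM means methoxymethyl. Primed locants refer to ring B of the target. The ring B oxygens are carried as MOM and triisopropylsilyl ethers rather than methyl ethers, because thiolate demethylation of a resorcinol dimethyl ether tends to stop after one methyl group and Lewis acidic demethylation would attack the prenyl groups.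

Step 1
Reactants: 1 2,4-dihydroxybenzaldehyde; 2 prenyl bromide (1-bromo-3-methylbut-2-ene)
Product: 3 2,4-dihydroxy-3-prenylbenzaldehyde
Conditions: KOH (2 M aq), 0 °C to rt
Reagents that add atoms: none
Why: Phenolate C-alkylation: in water the oxygens of the resorcinolate are shielded by hydrogen bonding, so the soft allylic bromide is attacked by ring carbon, preferentially C3 (ortho to both oxygens), and the C5 and O-alkylated isomers are separated at this inexpensive stage.

Step 2
Reactants: 3 2,4-dihydroxy-3-prenylbenzaldehyde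
Product: 4 2-hydroxy-4-(methoxymethoxy)-3-prenylbenzaldehyde
Conditions: MOMCl (1.1 equiv), K2CO3, acetone, 0 °C to rt
Reagents that add atoms: chloromethyl methyl ether (MOMCl), COCCl
Why: Williamson-type O-alkylation that distinguishes the two phenols because the C2 hydroxyl is tied up in a hydrogen bond to the formyl group, a selectivity routinely used on 2,4-dihydroxyaryl carbonyl compounds.

Step 3
Reactants: 4 2-hydroxy-4-(methoxymethoxy)-3-prenylbenzaldehyde; 5 methyl bromoacetate
Product: 7 methyl 6-(methoxymethoxy)-7-prenylbenzofuran-2-carboxylate, via aryloxyacetate 6 (not isolated)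
Conditions: K2CO3, DMF, 90 °C
Reagents that add atoms: none
Why: Haloacetate variant of the Rap-Stoermer benzofuran synthesis: O-alkylation gives 6, whose ester-activated methylene adds to the neighbouring aldehyde (intramolecular aldol, 5-exo-trig) and loses water to aromatise the furan ring, while the MOM ether and the prenyl group are inert to carbonate.

Step 4
Reactants: 8 methyl acetoacetate; 2 prenyl bromide
Product: 10 methyl 7-methyl-3-oxooct-6-enoate, via acetoacetate dianion 9 (not isolated)
Conditions: LiN(i-Pr)2 (2.1 equiv), THF, 0 °C; 2, 0 °C to rt; aq HCl quench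
Reagents that add atoms: none
Why: Weiler dianion alkylation: the terminal, more basic carbanion of 9 displaces bromide at the primary allylic carbon (SN2), so only the γ-carbon is prenylated.

Step 5
Reactants: 10 methyl 7-methyl-3-oxooct-6-enoate; 7 methyl 6-(methoxymethoxy)-7-prenylbenzofuran-2-carboxylate
Product: 13 4-hydroxy-6-[6-(methoxymethoxy)-7-prenylbenzofuran-2-yl]-5-prenyl-2H-pyran-2-one, via keto ester dianion 11 (not isolated), via diketo ester 12 (not isolated)
Conditions: 10 (2.2 equiv), LiN(i-Pr)2 (4.5 equiv), THF, -78 to 0 °C; 7, -78 °C to rt; cold aq HCl quench; then DBU, PhMe, 90 °C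
Reagents that add atoms: none
Why: Claisen-type γ-acylation of a β-keto ester dianion by an aryl ester (the dianion is taken in excess because the more acidic product quenches it) gives 12, and base-induced enol lactonisation (6-exo-trig addition-elimination at the methyl ester) is the standard closure to a 4-hydroxy-2-pyrone.

Step 6
Reactants: 13 4-hydroxy-6-[6-(methoxymethoxy)-7-prenylbenzofuran-2-yl]-5-prenyl-2H-pyran-2-one
Product: 14 4-(methoxymethoxy)-6-[6-(methoxymethoxy)-7-prenylbenzofuran-2-yl]-5-prenyl-2H-pyran-2-one
Conditions: MOMCl, K2CO3, acetone, 0 °C to rt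
Reagents that add atoms: chloromethyl methyl ether (MOMCl), COCCl
Why: O-alkylation of a vinylogous carboxylic acid: the hard chloromethyl ether reacts at the C4 oxygen of the pyronate, which keeps the 2-pyrone intact, and the acetal installed here serves as directing group for step 7 and as acid-labile mask of the C3' hydroxyl.

Step 7
Reactants: 14 4-(methoxymethoxy)-6-[6-(methoxymethoxy)-7-prenylbenzofuran-2-yl]-5-prenyl-2H-pyran-2-one
Product: 16 allyl 4-(methoxymethoxy)-6-[6-(methoxymethoxy)-7-prenylbenzofuran-2-yl]-2-oxo-5-prenyl-2H-pyran-3-carboxylate, via 3-lithiopyrone 15 (not isolated)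
Conditions: LiN(i-Pr)2 (1.15 equiv), THF, -78 °C; ClCO2CH2CH=CH2, -78 to -20 °C
Reagents that add atoms: allyl chloroformate, C=CCOC(=O)Cl
Why: Directed lithiation of a 4-alkoxy-2-pyrone occurs at C3, the sp2 C-H flanked by the lactone carbonyl and the coordinating MOM oxygen, and acylation of the vinyllithium by a chloroformate gives the ester; the allyl ester activates like a methyl ester but can later be cleaved under neutral conditions despite two ortho substituents.

Step 8
Reactants: 2 prenyl bromide; 17 ethynylmagnesium bromide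
Product: 18 5-methylhex-4-en-1-yne
Conditions: 17 (0.5 M in THF, 1.5 equiv), CuCl (5 mol %), THF, 0 to 40 °C; fractional distillation
Reagents that add atoms: none
Why: Copper-catalysed allylic substitution by an alkynyl Grignard reagent, which attacks prenyl bromide at the unhindered primary terminus and gives the skipped enyne, while the excess of 17 suppresses double alkylation.

Step 9
Reactants: 18 5-methylhex-4-en-1-yne
Product: 21 triisopropyl[(5-methylhex-4-en-1-yn-1-yl)oxy]silane, via lithium acetylide 19 (not isolated), via lithium ynolate 20 (not isolated)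
Conditions: n-BuLi (1.0 equiv), THF, -78 °C; t-BuOOLi (from t-BuOOH and LiN(SiMe3)2), -78 to 0 °C; i-Pr3SiOTf, -78 to 0 °C
Reagents that add atoms: tert-butyl hydroperoxide, CC(C)(C)OO; triisopropylsilyl triflate, CC(C)[Si](OS(=O)(=O)C(F)(F)F)(C(C)C)C(C)C
Why: Oxidation of a lithium acetylide by lithium tert-butyl peroxide (attack of the acetylide on peroxide oxygen) gives ynolate 20, which the bulky silyl triflate traps on oxygen rather than carbon; this is the standard entry to triisopropylsilyl ynol ethers, and the unactivated trisubstituted alkene is inert to the nucleophilic peroxide.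

Step 10
Reactants: 16 allyl 4-(methoxymethoxy)-6-[6-(methoxymethoxy)-7-prenylbenzofuran-2-yl]-2-oxo-5-prenyl-2H-pyran-3-carboxylate; 21 triisopropyl[(5-methylhex-4-en-1-yn-1-yl)oxy]silane
Product: 23 allyl 2-(methoxymethoxy)-4-[6-(methoxymethoxy)-7-prenylbenzofuran-2-yl]-3,5-diprenyl-6-(triisopropylsilyloxy)benzoate, via bicyclic lactone 22 (not isolated)
Conditions: 21 (3 equiv), PhMe, 120 °C, sealed tube, Ar
Reagents that add atoms: none
Why: The lactone carbonyl and the C3 allyl ester lower the LUMO of the pyrone diene (C3=C4-C5=C6) and place its largest coefficient at C6, while the HOMO of the silyl ynol ether is largest at the prenyl-bearing carbon, so a concerted, strongly asynchronous inverse-electron-demand [4+2] cycloaddition forms C6-C(prenyl) (C1'-C6' of the target) slightly ahead of C3-C(OSi) (C4'-C5'). The closest known reaction type is the Diels-Alder/cycloreversion benzannulation of 2-pyrone-3-carboxylates with ynamines, alkyl or silyl ynol ethers and ketene acetals. The one ring closed, the six-membered carbocycle that becomes ring B, arises by suprafacial [4πs+2πs] closure as part of 2-oxabicyclo[2.2.2]octadienone 22, and retro-[4+2] extrusion of CO2 from 22 delivers the arene at the correct oxidation level without an oxidant. No stereocentre survives, since the two bridgehead centres of racemic 22 are erased on aromatisation. The step needs regioselectivity, secured by the polarity match just described (it puts the new prenyl next to the benzofuran and the silyloxy group next to the ester), and chemoselectivity, secured because the three prenyl alkenes and the allyl alkene are far poorer donors than the ynol ether. The triisopropylsilyl ynol ether is used because the retro-ene fragmentation to a ketene that limits ethyl and tert-butyl ynol ethers would here require a silene, and because it comes off with fluoride.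

Step 11
Reactants: 23 allyl 2-(methoxymethoxy)-4-[6-(methoxymethoxy)-7-prenylbenzofuran-2-yl]-3,5-diprenyl-6-(triisopropylsilyloxy)benzoate
Product: 24 allyl 2-hydroxy-6-(methoxymethoxy)-4-[6-(methoxymethoxy)-7-prenylbenzofuran-2-yl]-3,5-diprenylbenzoate
Conditions: Bu4NF, AcOH (1:1), THF, 0 °C
Reagents that add atoms: none
Why: Fluoride-induced cleavage of an aryl silyl ether, driven by the Si-F bond and the salicylate-type phenoxide leaving group, with the acetic acid buffer keeping the medium neutral so that the allyl ester and the MOM ethers are untouched.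

Step 12
Reactants: 24 allyl 2-hydroxy-6-(methoxymethoxy)-4-[6-(methoxymethoxy)-7-prenylbenzofuran-2-yl]-3,5-diprenylbenzoate
Product: 25 allyl 2,6-dihydroxy-4-(6-hydroxy-7-prenylbenzofuran-2-yl)-3,5-diprenylbenzoate
Conditions: HCl (cat., 0.1 M), MeOH-THF, 35 °C
Reagents that add atoms: none
Why: Acid-catalysed transacetalisation of the aryl MOM ethers runs through an oxocarbenium ion far faster than protonation of a trisubstituted alkene, as in many syntheses of prenylated phenols, and the ring B hydroxyls are held by hydrogen bonds to the ester, which disfavours chroman formation.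

Step 13
Reactants: 25 allyl 2,6-dihydroxy-4-(6-hydroxy-7-prenylbenzofuran-2-yl)-3,5-diprenylbenzoate
Product: 27 CNP0322812.0 (5-(6-hydroxy-7-prenylbenzofuran-2-yl)-4,6-diprenylbenzene-1,3-diol), via resorcylic acid 26 (not isolated)
Conditions: Pd(PPh3)4 (5 mol %), morpholine (2 equiv), THF, rt, Ar; then DMF, 90 °C; work-up at pH 5
Reagents that add atoms: none
Why: Tsuji-Trost deallylation (zerovalent palladium ionises the allyl ester and morpholine traps the π-allyl complex) unmasks 26 without attack at the hindered carbonyl, and this 2,6-dihydroxybenzoic acid undergoes protodecarboxylation by ipso protonation on gentle heating, as γ-resorcylic acids do.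

Compound list
1 | 2,4-dihydroxybenzaldehyde | O=Cc1ccc(O)cc1O | starting material
2 | prenyl bromide (1-bromo-3-methylbut-2-ene) | CC(C)=CCBr | starting material
3 | 2,4-dihydroxy-3-prenylbenzaldehyde | O=Cc1ccc(O)c(CC=C(C)C)c1O | intermediate
4 | 2-hydroxy-4-(methoxymethoxy)-3-prenylbenzaldehyde | O=Cc1ccc(OCOC)c(CC=C(C)C)c1O | intermediate
5 | methyl bromoacetate | COC(=O)CBr | starting material
6 | methyl 2-[2-formyl-5-(methoxymethoxy)-6-prenylphenoxy]acetate | COC(=O)COc1c(C=O)ccc(OCOC)c1CC=C(C)C | intermediate
7 | methyl 6-(methoxymethoxy)-7-prenylbenzofuran-2-carboxylate | COC(=O)c1cc2ccc(OCOC)c(CC=C(C)C)c2o1 | intermediate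
8 | methyl acetoacetate | CC(=O)CC(=O)OC | starting material
9 | dilithium dianion (bis-enolate) of methyl acetoacetate | [Li+].[Li+].C=C([O-])C=C([O-])OC | intermediate
10 | methyl 7-methyl-3-oxooct-6-enoate | CC(C)=CCCC(=O)CC(=O)OC | intermediate
11 | dilithium 2,4-dianion (bis-enolate) of methyl 7-methyl-3-oxooct-6-enoate | [Li+].[Li+].CC(C)=CCC=C([O-])C=C([O-])OC | intermediate
12 | methyl 4-[6-(methoxymethoxy)-7-prenylbenzofuran-2-carbonyl]-7-methyl-3-oxooct-6-enoate (racemic, enolisable C4) | COC(=O)CC(=O)C(CC=C(C)C)C(=O)c1cc2ccc(OCOC)c(CC=C(C)C)c2o1 | intermediate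
13 | 4-hydroxy-6-[6-(methoxymethoxy)-7-prenylbenzofuran-2-yl]-5-prenyl-2H-pyran-2-one | O=c1cc(O)c(CC=C(C)C)c(-c2cc3ccc(OCOC)c(CC=C(C)C)c3o2)o1 | intermediate
14 | 4-(methoxymethoxy)-6-[6-(methoxymethoxy)-7-prenylbenzofuran-2-yl]-5-prenyl-2H-pyran-2-one | COCOc1cc(=O)oc(-c2cc3ccc(OCOC)c(CC=C(C)C)c3o2)c1CC=C(C)C | intermediate
15 | 3-lithio derivative of 14 | [Li]c1c(OCOC)c(CC=C(C)C)c(-c2cc3ccc(OCOC)c(CC=C(C)C)c3o2)oc1=O | intermediate
16 | allyl 4-(methoxymethoxy)-6-[6-(methoxymethoxy)-7-prenylbenzofuran-2-yl]-2-oxo-5-prenyl-2H-pyran-3-carboxylate | C=CCOC(=O)c1c(OCOC)c(CC=C(C)C)c(-c2cc3ccc(OCOC)c(CC=C(C)C)c3o2)oc1=O | intermediate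
17 | ethynylmagnesium bromide | C#C[Mg]Br | starting material
18 | 5-methylhex-4-en-1-yne | C#CCC=C(C)C | intermediate
19 | (5-methylhex-4-en-1-yn-1-yl)lithium | [Li]C#CCC=C(C)C | intermediate
20 | lithium 5-methylhex-4-en-1-yn-1-olate | [Li+].[O-]C#CCC=C(C)C | intermediate
21 | triisopropyl[(5-methylhex-4-en-1-yn-1-yl)oxy]silane | CC(C)=CCC#CO[Si](C(C)C)(C(C)C)C(C)C | intermediate
22 | allyl 5-(methoxymethoxy)-1-[6-(methoxymethoxy)-7-prenylbenzofuran-2-yl]-3-oxo-6,7-diprenyl-8-(triisopropylsilyloxy)-2-oxabicyclo[2.2.2]octa-5,7-diene-4-carboxylate (racemic, both bridgeheads transient) | C=CCOC(=O)C12C(=O)OC(c3cc4ccc(OCOC)c(CC=C(C)C)c4o3)(C(CC=C(C)C)=C1OCOC)C(CC=C(C)C)=C2O[Si](C(C)C)(C(C)C)C(C)C | intermediate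
23 | allyl 2-(methoxymethoxy)-4-[6-(methoxymethoxy)-7-prenylbenzofuran-2-yl]-3,5-diprenyl-6-(triisopropylsilyloxy)benzoate | C=CCOC(=O)c1c(OCOC)c(CC=C(C)C)c(-c2cc3ccc(OCOC)c(CC=C(C)C)c3o2)c(CC=C(C)C)c1O[Si](C(C)C)(C(C)C)C(C)C | intermediate
24 | allyl 2-hydroxy-6-(methoxymethoxy)-4-[6-(methoxymethoxy)-7-prenylbenzofuran-2-yl]-3,5-diprenylbenzoate | C=CCOC(=O)c1c(O)c(CC=C(C)C)c(-c2cc3ccc(OCOC)c(CC=C(C)C)c3o2)c(CC=C(C)C)c1OCOC | intermediate
25 | allyl 2,6-dihydroxy-4-(6-hydroxy-7-prenylbenzofuran-2-yl)-3,5-diprenylbenzoate | C=CCOC(=O)c1c(O)c(CC=C(C)C)c(-c2cc3ccc(O)c(CC=C(C)C)c3o2)c(CC=C(C)C)c1O | intermediate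
26 | 2,6-dihydroxy-4-(6-hydroxy-7-prenylbenzofuran-2-yl)-3,5-diprenylbenzoic acid | OC(=O)c1c(O)c(CC=C(C)C)c(-c2cc3ccc(O)c(CC=C(C)C)c3o2)c(CC=C(C)C)c1O | intermediate
27 | CNP0322812.0, 5-(6-hydroxy-7-prenylbenzofuran-2-yl)-4,6-diprenylbenzene-1,3-diol (achiral) | CC(C)=CCc1c(O)cc(O)c(CC=C(C)C)c1-c1cc2ccc(O)c(CC=C(C)C)c2o1 | target

Total step count: 13
Longest linear sequence: 10 steps (1, 2, 3, 5, 6, 7, 10, 11, 12, 13)

Steps most likely to fail

1. Step 10. The cycloaddition may be too slow. The diene is tetrasubstituted, and both the C4 oxygen and the electron-rich benzofuranyl group at C6 push electron density into it. On long heating the ynol ether may be consumed by oligomerisation or by oxygen-to-carbon silyl migration before it engages C6.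
Fallback, from 16 (with 2), rejoining at 24: the same two bonds are made with a more nucleophilic dienophile at the carboxylic acid oxidation level, and aromatisation then comes from an elimination. Dilithioacetate (AcOH, 2 equiv LiN(i-Pr)2, THF) is alkylated with 2 to give 5-methylhex-4-enoic acid F1. Double deprotonation and silylation (LiN(i-Pr)2, Me3SiCl) give 1,1-bis(trimethylsilyloxy)-5-methylhexa-1,4-diene F2. This ketene acetal should add to 16 in PhMe at 80 to 110 °C with the same polarity, its carbon C2 going to pyrone C6. Loss of CO2 and then of trimethylsilanol gives allyl 2-(methoxymethoxy)-4-[6-(methoxymethoxy)-7-prenylbenzofuran-2-yl]-3,5-diprenyl-6-(trimethylsilyloxy)benzoate F3. Brief K2CO3/MeOH treatment converts F3 into 24.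

2. Step 7. Three side processes can erode the C3 acylation: deprotonation at the doubly allylic CH2 on pyrone C5, attack of the amide on the lactone, and addition of 15 to the more electrophilic product.
Fallback, from 13, rejoining at 16: the ester is brought to C3 without a carbanion. O-acylation of 13 with allyl chloroformate and Et3N (CH2Cl2, 0 °C) gives allyl 6-[6-(methoxymethoxy)-7-prenylbenzofuran-2-yl]-2-oxo-5-prenyl-2H-pyran-4-yl carbonate F4. DMAP in warm PhMe induces oxygen-to-carbon carboxyl transfer. This Steglich-type rearrangement is the counterpart of the usual route to 3-acyl-4-hydroxy-2-pyrones, and it leads to the hydrogen-bonded allyl 4-hydroxy-6-[6-(methoxymethoxy)-7-prenylbenzofuran-2-yl]-2-oxo-5-prenyl-2H-pyran-3-carboxylate F5. MOMCl/K2CO3 then gives 16.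

3. Step 1. Poor regioselectivity (C3 against C5 and oxygen) and over-alkylation of the resorcinolate may leave little of the wanted isomer.
Fallback, from 1, rejoining at 3: the prenyl group is delivered intramolecularly by an aromatic Claisen rearrangement. Selective etherification of the free C4 hydroxyl of 1 with 3-chloro-3-methylbut-1-yne (K2CO3, KI, acetone, reflux) gives 2-hydroxy-4-[(2-methylbut-3-yn-2-yl)oxy]benzaldehyde F6. Semihydrogenation (H2, Pd/CaCO3 poisoned with Pb(OAc)2, quinoline) gives 2-hydroxy-4-[(2-methylbut-3-en-2-yl)oxy]benzaldehyde F7. Heating in N,N-diethylaniline at 130 °C should send the allyl unit by [3,3] shift to C3, the ortho carbon favoured by the bond fixation of the chelated salicylaldehyde, with allyl inversion to the prenyl group of 3.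

Further compounds
F1 | step 10 | 5-methylhex-4-enoic acid | CC(C)=CCCC(=O)O
F2 | step 10 | 1,1-bis(trimethylsilyloxy)-5-methylhexa-1,4-diene | CC(C)=CCC=C(O[Si](C)(C)C)O[Si](C)(C)C
F3 | step 10 | allyl 2-(methoxymethoxy)-4-[6-(methoxymethoxy)-7-prenylbenzofuran-2-yl]-3,5-diprenyl-6-(trimethylsilyloxy)benzoate | C=CCOC(=O)c1c(OCOC)c(CC=C(C)C)c(-c2cc3ccc(OCOC)c(CC=C(C)C)c3o2)c(CC=C(C)C)c1O[Si](C)(C)C
F4 | step 7 | allyl 6-[6-(methoxymethoxy)-7-prenylbenzofuran-2-yl]-2-oxo-5-prenyl-2H-pyran-4-yl carbonate | C=CCOC(=O)Oc1cc(=O)oc(-c2cc3ccc(OCOC)c(CC=C(C)C)c3o2)c1CC=C(C)C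
F5 | step 7 | allyl 4-hydroxy-6-[6-(methoxymethoxy)-7-prenylbenzofuran-2-yl]-2-oxo-5-prenyl-2H-pyran-3-carboxylate | C=CCOC(=O)c1c(O)c(CC=C(C)C)c(-c2cc3ccc(OCOC)c(CC=C(C)C)c3o2)oc1=O
F6 | step 1 | 2-hydroxy-4-[(2-methylbut-3-yn-2-yl)oxy]benzaldehyde | C#CC(C)(C)Oc1ccc(C=O)c(O)c1
F7 | step 1 | 2-hydroxy-4-[(2-methylbut-3-en-2-yl)oxy]benzaldehyde | C=CC(C)(C)Oc1ccc(C=O)c(O)c1
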